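**Retrosynthetic overview**
1. Target ⇒ 2-(trimethylsilyl)ethyl ester (fluoride cleavage) ⇒ allyl-bearing mixed diester + 3-bromofuran (hydroboration / B-alkyl Suzuki), so the furan enters only after all oxidations.
2. The two carboxyl groups ⇒ two CH2O-silyl arms, told apart as TBS (becomes CO2Me first) and TBDPS (becomes CO2H second).
3. C3–C5 chain ⇒ α-sulfonyl carbanion of fragment A (central CH2 from methyl phenyl sulfone) + primary iodide of fragment B, then desulfonylation.
4. Both stereocentres ⇒ lipase desymmetrisation of two achiral 2-substituted propane-1,3-diols made from malonates; the same (R)-monoacetate sense serves both ends because the free and the acetylated arm swap roles.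
5. Rings: none is built; the furan is bought as 3-bromofuran and attached in the second-last step.

Assumption: Burkholderia cepacia lipase acetylates the pro-R hydroxymethyl group of 2-alkylpropane-1,3-diols (the sense recalled for 2-benzyl-type diols), so 6 and 15 are the (R)-monoacetates; this is to be confirmed by Mosher ester analysis before going on.

**Fragment A**

Step 1
Reactants: 1 diethyl malonate; 2 5-bromo-2-methylpent-2-ene
Product: 4 diethyl 2-(4-methylpent-3-en-1-yl)propanedioate, via sodium malonate enolate 3 (not isolated)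
Conditions: 1 (2.5 equiv), NaH, THF/DMF, 0 °C; then 2, 60 °C
Reagents that add atoms: none
Why: Malonic ester alkylation, in which the enolate displaces the primary homoallylic bromide by SN2 and the excess of malonate suppresses dialkylation.

Step 2
Reactants: 4 diethyl 2-(4-methylpent-3-en-1-yl)propanedioate
Product: 5 2-(4-methylpent-3-en-1-yl)propane-1,3-diol
Conditions: LiAlH4, THF, 0 °C to reflux; then H2O
Reagents that add atoms: none
Why: LiAlH4 reduction of both esters gives the achiral, prochiral 1,3-diol, and the isolated trisubstituted alkene is inert to hydride.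

Step 3
Reactants: 5 2-(4-methylpent-3-en-1-yl)propane-1,3-diol
Product: 6 [(2R)-2-(hydroxymethyl)-6-methylhept-5-en-1-yl] acetate
Conditions: lipase PS (Burkholderia cepacia lipase, immobilised), vinyl acetate (4 equiv), MTBE, 25 °C; stopped at about 20% diacetate
Reagents that add atoms: vinyl acetate CC(=O)OC=C
Why: Enzymatic desymmetrisation by irreversible transesterification: the lipase (a serine hydrolase) passes its acyl-enzyme acetyl group only to the pro-R hydroxymethyl arm of the achiral diol, so this catalytic enantiotopic-group selection sets the first stereocentre (R), and the slight over-acetylation removes the minor enantiomer as diacetate.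

Step 4
Reactants: 6 [(2R)-2-(hydroxymethyl)-6-methylhept-5-en-1-yl] acetate
Product: 7 [(2S)-2-({[tert-butyl(dimethyl)silyl]oxy}methyl)-6-methylhept-5-en-1-yl] acetate
Conditions: TBSCl, imidazole, CH2Cl2, 0 °C
Reagents that add atoms: tert-butyldimethylsilyl chloride CC(C)(C)[Si](C)(C)Cl
Why: Imidazole-mediated silylation of the free primary alcohol is faster than acetyl migration, so the arm that later becomes the methyl ester is fixed as a TBS ether (the descriptor changes to S by priority only).

Step 5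
Reactants: 7 [(2S)-2-({[tert-butyl(dimethyl)silyl]oxy}methyl)-6-methylhept-5-en-1-yl] acetate
Product: 8 (2S)-2-({[tert-butyl(dimethyl)silyl]oxy}methyl)-6-methylhept-5-en-1-ol
Conditions: K2CO3 (0.3 equiv), MeOH, 0 °C
Reagents that add atoms: none
Why: Base-catalysed transesterification (Zemplén-type methanolysis) removes the acetate while the primary TBS ether stays in place at 0 °C.

Step 6
Reactants: 8 (2S)-2-({[tert-butyl(dimethyl)silyl]oxy}methyl)-6-methylhept-5-en-1-ol
Product: 9 tert-butyl{[(2R)-2-(iodomethyl)-6-methylhept-5-en-1-yl]oxy}dimethylsilane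
Conditions: PPh3, I2, imidazole, CH2Cl2, 0 °C to rt
Reagents that add atoms: iodine II
Why: Appel-type (Garegg–Samuelsson) iodination turns the primary alcohol into the iodide through an alkoxyphosphonium salt without touching any bond at the stereocentre.

Step 7
Reactants: 9 tert-butyl{[(2R)-2-(iodomethyl)-6-methylhept-5-en-1-yl]oxy}dimethylsilane; 10 methyl phenyl sulfone
Product: 12 tert-butyl(dimethyl)({(2S)-6-methyl-2-[2-(phenylsulfonyl)ethyl]hept-5-en-1-yl}oxy)silane, via (phenylsulfonyl)methyllithium 11 (not isolated)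
Conditions: 10 (3 equiv), n-BuLi, THF/DMPU, −78 °C; then 9, −78 °C to rt
Reagents that add atoms: none
Why: SN2 alkylation of the small α-sulfonyl carbanion adds the carbon that becomes the central CH2 of the chain and leaves the sulfone as the handle for fragment union.

**Fragment B**

Step 8
Reactants: 13 diethyl 2-(prop-2-en-1-yl)propanedioate
Product: 14 2-(prop-2-en-1-yl)propane-1,3-diol
Conditions: LiAlH4, THF, 0 °C to reflux; then H2O
Reagents that add atoms: none
Why: LiAlH4 reduction of the malonate gives the second achiral, prochiral 1,3-diol, with the terminal alkene untouched.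

Step 9
Reactants: 14 2-(prop-2-en-1-yl)propane-1,3-diol
Product: 15 [(2R)-2-(hydroxymethyl)pent-4-en-1-yl] acetate
Conditions: lipase PS (Burkholderia cepacia lipase, immobilised), vinyl acetate (4 equiv), MTBE, 25 °C; run to about 30% diacetate
Reagents that add atoms: vinyl acetate CC(=O)OC=C
Why: The same lipase-catalysed enantiotopic-group-selective transesterification acetylates the pro-R arm and sets the second stereocentre (R), with the deliberate over-acetylation (coupled kinetic resolution) raising the ee of the monoacetate.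

Step 10
Reactants: 15 [(2R)-2-(hydroxymethyl)pent-4-en-1-yl] acetate
Product: 16 [(2S)-2-(iodomethyl)pent-4-en-1-yl] acetate
Conditions: PPh3, I2, imidazole, CH2Cl2, 0 °C
Reagents that add atoms: iodine II
Why: Appel-type iodination of the free arm (here the future chain arm) is fast enough to outrun acetyl migration and does not touch the stereocentre.

Step 11
Reactants: 16 [(2S)-2-(iodomethyl)pent-4-en-1-yl] acetate
Product: 17 (2S)-2-(iodomethyl)pent-4-en-1-ol
Conditions: HCl (0.2 equiv), MeOH, 0 °C to rt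
Reagents that add atoms: none
Why: Acid-catalysed transesterification removes the acetate without generating an alkoxide next to the iodide, so neither oxetane closure nor substitution of iodide can compete.

Step 12
Reactants: 17 (2S)-2-(iodomethyl)pent-4-en-1-ol
Product: 18 tert-butyl{[(2S)-2-(iodomethyl)pent-4-en-1-yl]oxy}diphenylsilane
Conditions: TBDPSCl, imidazole, CH2Cl2, 0 °C to rt
Reagents that add atoms: tert-butyldiphenylsilyl chloride CC(C)(C)[Si](Cl)(c1ccccc1)c1ccccc1
Why: Silylation gives the robust TBDPS ether on the arm that becomes the free acid, orthogonal to the TBS ether of fragment A.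

**Union and end game**

Step 13
Reactants: 12 tert-butyl(dimethyl)({(2S)-6-methyl-2-[2-(phenylsulfonyl)ethyl]hept-5-en-1-yl}oxy)silane; 18 tert-butyl{[(2S)-2-(iodomethyl)pent-4-en-1-yl]oxy}diphenylsilane
Product: 20 tert-butyl{[(2S,6R)-6-({[tert-butyl(diphenyl)silyl]oxy}methyl)-2-(4-methylpent-3-en-1-yl)-4-(phenylsulfonyl)non-8-en-1-yl]oxy}dimethylsilane (both C4 epimers), via lithiated sulfone 19 (not isolated)
Conditions: 12 (1.2 equiv), n-BuLi, THF, −78 °C; then 18, DMPU, −78 °C to rt
Reagents that add atoms: none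
Why: Sulfone carbanion alkylation (SN2 on the primary iodide) joins the fragments into the full carbon chain, and neither stereocentre is acidic or involved.

Step 14
Reactants: 20 coupled sulfone (both C4 epimers)
Product: 21 tert-butyl{[(2R,6S)-6-({[tert-butyl(diphenyl)silyl]oxy}methyl)-2-(4-methylpent-3-en-1-yl)non-8-en-1-yl]oxy}dimethylsilane
Conditions: Na(Hg) (6% Na), Na2HPO4, MeOH/THF, −20 °C to 0 °C
Reagents that add atoms: none
Why: Reductive desulfonylation by electron transfer cleaves the C–S bond and protonation gives the CH2 group, which erases the epimeric sulfone centre and leaves alkenes and silyl ethers alone.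

Step 15
Reactants: 21 bis-silyl ether
Product: 22 (2R,6S)-6-({[tert-butyl(diphenyl)silyl]oxy}methyl)-2-(4-methylpent-3-en-1-yl)non-8-en-1-ol
Conditions: PPTS (0.3 equiv), MeOH, rt
Reagents that add atoms: none
Why: Mild acid-catalysed methanolysis cleaves the primary TBS ether much faster than the bulkier TBDPS ether, freeing only the arm destined for the methyl ester.

Step 16
Reactants: 22 mono-TBDPS alcohol
Product: 24 (2R,6S)-6-({[tert-butyl(diphenyl)silyl]oxy}methyl)-2-(4-methylpent-3-en-1-yl)non-8-enoic acid, via aldehyde 23 (not isolated)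
Conditions: TEMPO (0.2 equiv), PhI(OAc)2 (2.5 equiv), MeCN/H2O, 0 °C to rt
Reagents that add atoms: water O
Why: Oxoammonium (TEMPO) oxidation takes the primary alcohol to the aldehyde and its hydrate on to the acid at near-neutral pH, so the α-stereocentre is not epimerised and the alkenes and TBDPS ether survive.

Step 17
Reactants: 24 acid
Product: 25 methyl (2R,6S)-6-({[tert-butyl(diphenyl)silyl]oxy}methyl)-2-(4-methylpent-3-en-1-yl)non-8-enoate
Conditions: TMSCHN2, PhMe/MeOH, 0 °C
Reagents that add atoms: (trimethylsilyl)diazomethane C[Si](C)(C)C=[N+]=[N-]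
Why: Base-free O-methylation of the carboxylic acid by the diazoalkane gives the methyl ester with no risk to the α-stereocentre.

Step 18
Reactants: 25 methyl ester
Product: 26 methyl (2R,6S)-6-(hydroxymethyl)-2-(4-methylpent-3-en-1-yl)non-8-enoate
Conditions: TBAF, AcOH (1:1), THF, rt
Reagents that add atoms: none
Why: Fluoride-driven desilylation removes the TBDPS group, and the acetic acid buffer keeps the methyl ester and its α-stereocentre safe.

Step 19
Reactants: 26 hydroxy ester
Product: 28 (2S,6R)-6-(methoxycarbonyl)-10-methyl-2-(prop-2-en-1-yl)undec-9-enoic acid, via aldehyde 27 (not isolated)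
Conditions: TEMPO (0.2 equiv), PhI(OAc)2 (2.5 equiv), MeCN/H2O, 0 °C to rt
Reagents that add atoms: water O
Why: The same TEMPO oxidation through the aldehyde hydrate makes the second carboxyl group while no furan is yet present and without epimerising either α-stereocentre.

Step 20
Reactants: 28 acid ester
Product: 29 1-methyl 7-[2-(trimethylsilyl)ethyl] (2R,6S)-2-(4-methylpent-3-en-1-yl)-6-(prop-2-en-1-yl)heptanedioate
Conditions: 2-(trimethylsilyl)ethanol, DCC, DMAP (0.1 equiv), CH2Cl2, 0 °C to rt
Reagents that add atoms: 2-(trimethylsilyl)ethanol C[Si](C)(C)CCO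
Why: Steglich esterification masks the acid, which would otherwise consume the borane, as an ester that fluoride removes in the presence of the methyl ester.

Step 21
Reactants: 29 allyl diester; 30 3-bromofuran
Product: 32 1-methyl 7-[2-(trimethylsilyl)ethyl] (2R,6S)-6-[3-(furan-3-yl)propyl]-2-(4-methylpent-3-en-1-yl)heptanedioate, via alkylborane 31 (not isolated)
Conditions: 9-BBN, THF, 0 °C to rt; then 30 (1.5 equiv), Pd(dppf)Cl2 (5 mol%), K3PO4 (aq), DMF, 50 °C
Reagents that add atoms: none
Why: Anti-Markovnikov hydroboration by 9-BBN takes only the terminal alkene (the trisubstituted alkene and the esters are left), and the B-alkyl Suzuki–Miyaura coupling with the heteroaryl bromide then builds the 3-(furan-3-yl)propyl chain.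

Step 22
Reactants: 32 furyl diester
Product: 33 (2S,6R)-2-[3-(furan-3-yl)propyl]-6-(methoxycarbonyl)-10-methylundec-9-enoic acid
Conditions: TBAF, THF, 0 °C to rt; then AcOH
Reagents that add atoms: none
Why: Fluoride attack at silicon triggers β-elimination of the 2-(trimethylsilyl)ethyl ester (loss of ethene and Me3SiF), which frees the acid while the methyl ester, furan, alkene and both stereocentres are untouched.

**Compound list**
1 | diethyl malonate | CCOC(=O)CC(=O)OCC | starting material
2 | 5-bromo-2-methylpent-2-ene | CC(C)=CCCBr | starting material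
3 | sodium enolate of diethyl malonate | CCOC(=O)[CH-]C(=O)OCC.[Na+] | intermediate
4 | diethyl 2-(4-methylpent-3-en-1-yl)propanedioate | CCOC(=O)C(CCC=C(C)C)C(=O)OCC | intermediate
5 | 2-(4-methylpent-3-en-1-yl)propane-1,3-diol (achiral) | OCC(CCC=C(C)C)CO | intermediate
6 | [(2R)-2-(hydroxymethyl)-6-methylhept-5-en-1-yl] acetate | OC[C@@H](CCC=C(C)C)COC(C)=O | intermediate
7 | [(2S)-2-({[tert-butyl(dimethyl)silyl]oxy}methyl)-6-methylhept-5-en-1-yl] acetate | CC(C)(C)[Si](C)(C)OC[C@@H](CCC=C(C)C)COC(C)=O | intermediate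
8 | (2S)-2-({[tert-butyl(dimethyl)silyl]oxy}methyl)-6-methylhept-5-en-1-ol | CC(C)(C)[Si](C)(C)OC[C@@H](CCC=C(C)C)CO | intermediate
9 | tert-butyl{[(2R)-2-(iodomethyl)-6-methylhept-5-en-1-yl]oxy}dimethylsilane | CC(C)(C)[Si](C)(C)OC[C@@H](CCC=C(C)C)CI | intermediate
10 | methyl phenyl sulfone | CS(=O)(=O)c1ccccc1 | starting material
11 | (phenylsulfonyl)methyllithium | [Li]CS(=O)(=O)c1ccccc1 | intermediate
12 | tert-butyl(dimethyl)({(2S)-6-methyl-2-[2-(phenylsulfonyl)ethyl]hept-5-en-1-yl}oxy)silane | CC(C)(C)[Si](C)(C)OC[C@@H](CCC=C(C)C)CCS(=O)(=O)c1ccccc1 | intermediate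
13 | diethyl 2-(prop-2-en-1-yl)propanedioate (diethyl allylmalonate) | C=CCC(C(=O)OCC)C(=O)OCC | starting material
14 | 2-(prop-2-en-1-yl)propane-1,3-diol (achiral) | C=CCC(CO)CO | intermediate
15 | [(2R)-2-(hydroxymethyl)pent-4-en-1-yl] acetate | OC[C@@H](CC=C)COC(C)=O | intermediate
16 | [(2S)-2-(iodomethyl)pent-4-en-1-yl] acetate | IC[C@@H](CC=C)COC(C)=O | intermediate
17 | (2S)-2-(iodomethyl)pent-4-en-1-ol | IC[C@@H](CC=C)CO | intermediate
18 | tert-butyl{[(2S)-2-(iodomethyl)pent-4-en-1-yl]oxy}diphenylsilane | IC[C@@H](CC=C)CO[Si](c1ccccc1)(c1ccccc1)C(C)(C)C | intermediate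
19 | α-lithio derivative of sulfone 12 (lithium on the carbon bearing sulfur) | CC(C)(C)[Si](C)(C)OC[C@@H](CCC=C(C)C)CC([Li])S(=O)(=O)c1ccccc1 | intermediate
20 | tert-butyl{[(2S,6R)-6-({[tert-butyl(diphenyl)silyl]oxy}methyl)-2-(4-methylpent-3-en-1-yl)-4-(phenylsulfonyl)non-8-en-1-yl]oxy}dimethylsilane, both C4 epimers | CC(C)(C)[Si](C)(C)OC[C@@H](CCC=C(C)C)CC(C[C@@H](CC=C)CO[Si](c1ccccc1)(c1ccccc1)C(C)(C)C)S(=O)(=O)c1ccccc1 | intermediate
21 | tert-butyl{[(2R,6S)-6-({[tert-butyl(diphenyl)silyl]oxy}methyl)-2-(4-methylpent-3-en-1-yl)non-8-en-1-yl]oxy}dimethylsilane | CC(C)(C)[Si](C)(C)OC[C@@H](CCC=C(C)C)CCC[C@@H](CC=C)CO[Si](c1ccccc1)(c1ccccc1)C(C)(C)C | intermediate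
22 | (2R,6S)-6-({[tert-butyl(diphenyl)silyl]oxy}methyl)-2-(4-methylpent-3-en-1-yl)non-8-en-1-ol | OC[C@@H](CCC=C(C)C)CCC[C@@H](CC=C)CO[Si](c1ccccc1)(c1ccccc1)C(C)(C)C | intermediate
23 | (2R,6S)-6-({[tert-butyl(diphenyl)silyl]oxy}methyl)-2-(4-methylpent-3-en-1-yl)non-8-enal | O=C[C@@H](CCC=C(C)C)CCC[C@@H](CC=C)CO[Si](c1ccccc1)(c1ccccc1)C(C)(C)C | intermediate
24 | (2R,6S)-6-({[tert-butyl(diphenyl)silyl]oxy}methyl)-2-(4-methylpent-3-en-1-yl)non-8-enoic acid | OC(=O)[C@@H](CCC=C(C)C)CCC[C@@H](CC=C)CO[Si](c1ccccc1)(c1ccccc1)C(C)(C)C | intermediate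
25 | methyl (2R,6S)-6-({[tert-butyl(diphenyl)silyl]oxy}methyl)-2-(4-methylpent-3-en-1-yl)non-8-enoate | COC(=O)[C@@H](CCC=C(C)C)CCC[C@@H](CC=C)CO[Si](c1ccccc1)(c1ccccc1)C(C)(C)C | intermediate
26 | methyl (2R,6S)-6-(hydroxymethyl)-2-(4-methylpent-3-en-1-yl)non-8-enoate | COC(=O)[C@@H](CCC=C(C)C)CCC[C@@H](CC=C)CO | intermediate
27 | methyl (2R,6S)-6-formyl-2-(4-methylpent-3-en-1-yl)non-8-enoate | COC(=O)[C@@H](CCC=C(C)C)CCC[C@@H](CC=C)C=O | intermediate
28 | (2S,6R)-6-(methoxycarbonyl)-10-methyl-2-(prop-2-en-1-yl)undec-9-enoic acid | COC(=O)[C@@H](CCC=C(C)C)CCC[C@@H](CC=C)C(=O)O | intermediate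
29 | 1-methyl 7-[2-(trimethylsilyl)ethyl] (2R,6S)-2-(4-methylpent-3-en-1-yl)-6-(prop-2-en-1-yl)heptanedioate | COC(=O)[C@@H](CCC=C(C)C)CCC[C@@H](CC=C)C(=O)OCC[Si](C)(C)C | intermediate
30 | 3-bromofuran | Brc1ccoc1 | starting material
31 | B-alkyl-9-BBN adduct of 29 (9-borabicyclo[3.3.1]nonan-9-yl on the terminal carbon of the former allyl group; geometry at both stereocentres unchanged) | COC(=O)[C@@H](CCC=C(C)C)CCC[C@@H](CCCB1C2CCCC1CCC2)C(=O)OCC[Si](C)(C)C | intermediate
32 | 1-methyl 7-[2-(trimethylsilyl)ethyl] (2R,6S)-6-[3-(furan-3-yl)propyl]-2-(4-methylpent-3-en-1-yl)heptanedioate | COC(=O)[C@@H](CCC=C(C)C)CCC[C@@H](CCCc1ccoc1)C(=O)OCC[Si](C)(C)C | intermediate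
33 | (2S,6R)-2-[3-(furan-3-yl)propyl]-6-(methoxycarbonyl)-10-methylundec-9-enoic acid | COC(=O)[C@@H](CCC=C(C)C)CCC[C@@H](CCCc1ccoc1)C(=O)O | target

**Totals**
Total step count: 22. Longest linear sequence: 17 steps (steps 1–7, then 13–22); the fragment B branch (steps 8–12) joins at step 13.

**Three steps most likely to fail, each with a fallback**

Step 9 (lipase acetylation of the small allyl diol 14). Allyl and CH2OH differ little in size, so the ee may be too low, and the minor enantiomer ends up as an inseparable diastereomer after step 13. The fallback sets out from 14 and comes back at 18. Diol 14 is peracetylated (Ac2O, pyridine) to 2-(prop-2-en-1-yl)propane-1,3-diyl diacetate F1. The same lipase in pH 7 phosphate buffer then hydrolyses the same enantiotopic arm, and over-hydrolysis to 14 again sharpens the ee. This gives the antipodal monoacetate [(2S)-2-(hydroxymethyl)pent-4-en-1-yl] acetate F2, whose free hydroxyl is now the future carboxyl arm. Silylation (TBDPSCl, imidazole) gives [(2R)-2-({[tert-butyl(diphenyl)silyl]oxy}methyl)pent-4-en-1-yl] acetate F3. Methanolysis (K2CO3, MeOH, 0 °C) gives (2R)-2-({[tert-butyl(diphenyl)silyl]oxy}methyl)pent-4-en-1-ol F4, and iodination (PPh3, I2, imidazole) gives 18. This also bypasses iodo alcohol 17.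

Step 13 (SN2 of a secondary-type sulfonyl carbanion on a β-branched iodide). It may be slow or give elimination. The fallback sets out from 18 and 8 and comes back at 20; it exchanges the roles of the fragments and uses a far more reactive electrophile. Iodide 18 is alkylated with the small anion 11 (as in step 7) to tert-butyl(diphenyl)({(2R)-2-[2-(phenylsulfonyl)ethyl]pent-4-en-1-yl}oxy)silane F5. Alcohol 8 is converted (Tf2O, 2,6-lutidine, CH2Cl2, −78 °C) into [(2R)-2-({[tert-butyl(dimethyl)silyl]oxy}methyl)-6-methylhept-5-en-1-yl] trifluoromethanesulfonate F6. F5 is deprotonated (n-BuLi, THF, −78 °C) to its α-lithio derivative F7, which displaces the triflate of F6 at −78 °C to give the same sulfone 20.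

Step 21 (late B-alkyl Suzuki coupling with 3-bromofuran). Protodeboronation, sluggish transmetalation or ester hydrolysis in the basic aqueous medium could lower the yield. The fallback sets out from 29 (through borane 31) and comes back at 32. Borane 31 is oxidised (NaBO3·4H2O, THF/H2O, 0 °C) to 1-methyl 7-[2-(trimethylsilyl)ethyl] (2R,6S)-6-(3-hydroxypropyl)-2-(4-methylpent-3-en-1-yl)heptanedioate F8. F8 is iodinated at once (PPh3, I2, imidazole), before it can lactonise, to the (2R,6S)-6-(3-iodopropyl) diester F9. Zinc insertion (Zn dust, LiCl, THF) gives the (2R,6S)-6-[3-(iodozincio)propyl] diester F10. Base-free Negishi coupling of F10 with 3-bromofuran 30 (Pd(OAc)2, SPhos, THF, rt) gives 32.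

**Further compounds**
F1 | step 9 | 2-(prop-2-en-1-yl)propane-1,3-diyl diacetate | CC(=O)OCC(CC=C)COC(C)=O
F2 | step 9 | [(2S)-2-(hydroxymethyl)pent-4-en-1-yl] acetate | CC(=O)OC[C@@H](CC=C)CO
F3 | step 9 | [(2R)-2-({[tert-butyl(diphenyl)silyl]oxy}methyl)pent-4-en-1-yl] acetate | CC(=O)OC[C@@H](CC=C)CO[Si](c1ccccc1)(c1ccccc1)C(C)(C)C
F4 | step 9 | (2R)-2-({[tert-butyl(diphenyl)silyl]oxy}methyl)pent-4-en-1-ol | OC[C@@H](CC=C)CO[Si](c1ccccc1)(c1ccccc1)C(C)(C)C
F5 | step 13 | tert-butyl(diphenyl)({(2R)-2-[2-(phenylsulfonyl)ethyl]pent-4-en-1-yl}oxy)silane | O=S(=O)(CC[C@@H](CC=C)CO[Si](c1ccccc1)(c1ccccc1)C(C)(C)C)c1ccccc1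
F6 | step 13 | [(2R)-2-({[tert-butyl(dimethyl)silyl]oxy}methyl)-6-methylhept-5-en-1-yl] trifluoromethanesulfonate | CC(C)(C)[Si](C)(C)OC[C@@H](CCC=C(C)C)COS(=O)(=O)C(F)(F)F
F7 | step 13 | α-lithio derivative of sulfone F5 | O=S(=O)(C([Li])C[C@@H](CC=C)CO[Si](c1ccccc1)(c1ccccc1)C(C)(C)C)c1ccccc1
F8 | step 21 | 1-methyl 7-[2-(trimethylsilyl)ethyl] (2R,6S)-6-(3-hydroxypropyl)-2-(4-methylpent-3-en-1-yl)heptanedioate | COC(=O)[C@@H](CCC=C(C)C)CCC[C@@H](CCCO)C(=O)OCC[Si](C)(C)C
F9 | step 21 | 1-methyl 7-[2-(trimethylsilyl)ethyl] (2R,6S)-6-(3-iodopropyl)-2-(4-methylpent-3-en-1-yl)heptanedioate | COC(=O)[C@@H](CCC=C(C)C)CCC[C@@H](CCCI)C(=O)OCC[Si](C)(C)C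
F10 | step 21 | 1-methyl 7-[2-(trimethylsilyl)ethyl] (2R,6S)-6-[3-(iodozincio)propyl]-2-(4-methylpent-3-en-1-yl)heptanedioate | COC(=O)[C@@H](CCC=C(C)C)CCC[C@@H](CCC[Zn]I)C(=O)OCC[Si](C)(C)C
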